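Retrosynthesis (labdane numbering): the C6 angelate C–O bond is cut first, the C8 carbinol is traced back to the exocyclic C8=C17 alkene, ring B is opened at C6–C7 (retro carbonyl-ene), C9–C10 is cut by a retro oxy-Cope shift that restores C6–C7 in an acyclic dienol, and that C6–C7 bond is finally cut into β-cyclocitral and an allyl chloride made from (R)-linalool.
Enabling feature: the six atoms of ring B (C10–C5–C6–C7–C8–C9) hold an oxygen on C6 beside the ring-fusion carbon C5, the C8 carbinol two bonds further on across C7, and the crowded bond from C9 to quaternary C10, so they are the chair of the 1,5-dien-3-ol C10=C5–C6(O)–C7–C8=C9.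
Forward order: ring A is bought; the chain is joined at C6–C7 by an allylbarium addition; the [3,3] shift moves the junction to C9–C10; ring B closes at C6–C7 by a type-2 carbonyl-ene reaction; C6 is then re-set, C8 hydrated and the ester added last.
Stereochemistry: C13 comes from (R)-linalool; a temporary 6S carbinol (CBS reduction) is relayed by the chair to C10 (β-methyl) and C9 (α-H); C5 (α-H) comes from enolate protonation; C6 (α-oxygen) from a thermodynamically controlled dissolving-metal reduction of the 6-ketone; C8 (α-OH) from α-face epoxidation and hydride opening; the Z ester geometry from angelic acid.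
Key step: step 7

Remark: a closed type-2 ene transition state is assumed to need the C6–O bond syn to C8–C17, which on the ring-B chair is the axial 6β position, so C6 is not taken from the ene step but re-set through the 6-ketone (steps 9 and 10). α/β refer to the usual labdane drawing with the C20 methyl on the β face.

Step 1
Reactants: 1 (R)-linalool
Product: 2 (3R)-3,7-dimethyl-3-(triethylsilyloxy)octa-1,6-diene
Conditions: TESOTf, 2,6-lutidine, CH2Cl2, −78 to 0 °C
Reagents that add atoms: triethylsilyl trifluoromethanesulfonate, CC[Si](CC)(CC)OS(=O)(=O)C(F)(F)F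
Why: Silylation of a tertiary alcohol with a silyl triflate and a hindered pyridine base is reliable and removes the only acidic proton before the organobarium, KH and Lewis-acid steps, without touching C13.

Step 2
Reactants: 2 (3R)-3,7-dimethyl-3-(triethylsilyloxy)octa-1,6-diene
Product: 3 (2E,6R)-2,6-dimethyl-6-(triethylsilyloxy)octa-2,7-dien-1-ol
Conditions: SeO2 (cat.), t-BuOOH, salicylic acid (cat.), CH2Cl2, 0 °C to rt
Reagents that add atoms: SeO2, O=[Se]=O; tert-butyl hydroperoxide, CC(C)(C)OO
Why: Catalytic SeO2 allylic oxidation (ene reaction, then [2,3]-sigmatropic shift) of a trisubstituted alkene attacks the E-methyl group of the gem-dimethyl end, and the vinyl group has no allylic hydrogen, so the E allylic alcohol should form.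

Step 3
Reactants: 3 (2E,6R)-2,6-dimethyl-6-(triethylsilyloxy)octa-2,7-dien-1-ol
Product: 4 (3R,6E)-8-chloro-3,7-dimethyl-3-(triethylsilyloxy)octa-1,6-diene
Conditions: MsCl, LiCl, 2,4,6-collidine, DMF, 0 °C
Reagents that add atoms: LiCl, [Li+].[Cl-]
Why: In-situ mesylation and SN2 displacement by chloride under non-acidic conditions converts a primary allylic alcohol into the chloride without allylic transposition or loss of the E geometry, and the tertiary silyl ether is inert.

Step 4
Reactants: 4 (3R,6E)-8-chloro-3,7-dimethyl-3-(triethylsilyloxy)octa-1,6-diene; 5 β-cyclocitral (2,6,6-trimethylcyclohex-1-ene-1-carbaldehyde)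
Product: 7 (1RS,3E,7R)-3,7-dimethyl-7-(triethylsilyloxy)-1-(2,6,6-trimethylcyclohex-1-en-1-yl)nona-3,8-dien-1-ol (both C6 epimers in labdane numbering), via allylbarium chloride 6 (not isolated)
Conditions: activated zerovalent barium (BaI2, lithium biphenylide, THF, rt); 4, −78 °C; then 5, −78 °C; H2O
Reagents that add atoms: none
Why: Allylbarium reagents add to aldehydes through the carbon that carried the halogen (α-selective 1,2-addition) and keep their alkene geometry at −78 °C, so C6–C7 should form with the E C8=C9 alkene intact; the new C6 centre is uncontrolled and is erased in step 5.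

Step 5
Reactants: 7 (1RS,3E,7R)-dienol
Product: 8 (3E,7R)-3,7-dimethyl-7-(triethylsilyloxy)-1-(2,6,6-trimethylcyclohex-1-en-1-yl)nona-3,8-dien-1-one
Conditions: Dess–Martin periodinane, pyridine, CH2Cl2, 0 °C
Reagents that add atoms: none
Why: Dess–Martin oxidation under buffered, non-enolising conditions gives β,γ-unsaturated ketones without moving the C8=C9 alkene into conjugation, and it removes the uncontrolled carbinol centre.

Step 6
Reactants: 8 (3E,7R)-dienone
Product: 9 (1S,3E,7R)-3,7-dimethyl-7-(triethylsilyloxy)-1-(2,6,6-trimethylcyclohex-1-en-1-yl)nona-3,8-dien-1-ol (6S in labdane numbering)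
Conditions: (R)-2-methyl-CBS-oxazaborolidine [(R)-1-methyl-3,3-diphenyltetrahydro-1H,3H-pyrrolo[1,2-c][1,3,2]oxazaborole] (cat.), catecholborane, toluene, −78 °C; then MeOH, H2O
Reagents that add atoms: none
Why: In this Corey–Bakshi–Shibata reduction the fully substituted cyclohexenyl group is the large substituent and the CH2 group the small one, so the (R)-catalyst should deliver hydride in the sense that turns acetophenone into (S)-1-phenylethanol and give the 6S carbinol, while catecholborane at −78 °C does not hydroborate the alkenes.

Step 7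
Reactants: 9 (1S,3E,7R)-dienol
Product: 12 (13R)-13-(triethylsilyloxy)-6,7-secolabda-7,14-dien-6-al (5α-H; 9α-H; 10β-methyl; isopropenyl group on C9), via potassium alkoxide 10 (not isolated), via potassium enolate 11 (not isolated)
Conditions: KH, 18-crown-6, THF, 0 to 50 °C; then AcOH, THF, −78 °C
Reagents that add atoms: none
Why: Deprotonation gives the potassium alkoxide, whose oxyanion weakens C6–C7, and a concerted [3,3]-sigmatropic shift through a chair forms C9–C10 and cuts C6–C7 to give the aldehyde enolate, which is then protonated at C5; the closest known reaction type is the anionic oxy-Cope rearrangement of acyclic secondary 1,5-dien-3-ols. No ring closes in this step: the six atoms of the chair are those of ring B, but C6–C7 is open in the product and is re-formed in step 8. C10 and C9 are set together by the chair under control of the 6S carbinol: the C20 methyl, cis to C6 on the ring-A alkene, is axial and becomes 10β, and C11, trans to C7 on the E alkene, is equatorial, which leaves 9α-H. C5 is set by protonation of the enolate at −78 °C on the α face, opposite the syn-axial C19 and C20 methyl groups, which places the formyl group equatorial and trans to the C9 substituent on ring A. The selectivity needed is the chair with the oxyanion equatorial over the chair with it axial (which would invert both C9 and C10) and over boats; the substrate secures it because an axial substituent on C6 is 1,3-diaxial to the axial C20 methyl, so only hydrogen fits there.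

Step 8
Reactants: 12 (13R)-13-(triethylsilyloxy)-6,7-secolabda-7,14-dien-6-al
Product: 13 (13R)-13-(triethylsilyloxy)labda-8(17),14-dien-6β-ol
Conditions: Me2AlCl, CH2Cl2, −78 to −20 °C; then H2O
Reagents that add atoms: none
Why: The Me2AlCl-promoted type-2 intramolecular carbonyl-ene reaction (isopropenyl group tethered through its central carbon C8) forms C6–C7 and passes a C17 hydrogen to oxygen, closing ring B as a trans-fused chair because the formyl group and the C9 chain are both equatorial on ring A; the closed transition state needs the C6–O bond syn to C8–C17, that is axial, so the 6β-alcohol is expected, and any 6α epimer is equally useful because C6 is re-set in steps 9 and 10.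

Step 9
Reactants: 13 (13R)-13-(triethylsilyloxy)labda-8(17),14-dien-6β-ol
Product: 14 (13R)-13-(triethylsilyloxy)labda-8(17),14-dien-6-one
Conditions: Dess–Martin periodinane, pyridine, CH2Cl2, 0 °C to rt
Reagents that add atoms: none
Why: Dess–Martin oxidation of the strained axial alcohol (relief of the two syn-axial methyl/oxygen contacts) should give the β,γ-unsaturated 6-ketone under buffered conditions that leave the 8(17) alkene out of conjugation and C5 untouched.

Step 10
Reactants: 14 (13R)-13-(triethylsilyloxy)labda-8(17),14-dien-6-one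
Product: 15 (13R)-13-(triethylsilyloxy)labda-8(17),14-dien-6α-ol
Conditions: Li, NH3 (l), THF, t-BuOH, −78 °C; then NH4Cl
Reagents that add atoms: none
Why: Dissolving-metal reduction of a hindered cyclohexanone gives the more stable equatorial alcohol (as with 11-oxo steroids, whose axial side is likewise flanked by two angular methyl groups), because the intermediate α-oxy carbanion keeps oxygen away from the syn-axial C19 and C20 methyls and is protonated on the β face, which sets 6α-OH; isolated alkenes are not reduced.

Step 11
Reactants: 15 (13R)-13-(triethylsilyloxy)labda-8(17),14-dien-6α-ol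
Product: 16 (13R)-8α,17-epoxy-13-(triethylsilyloxy)labd-14-en-6α-ol
Conditions: mCPBA, NaHCO3, CH2Cl2, 0 °C
Reagents that add atoms: meta-chloroperoxybenzoic acid, OOC(=O)c1cccc(Cl)c1
Why: Peracid (Prilezhaev) epoxidation picks the 1,1-disubstituted 8(17) alkene over the monosubstituted vinyl group, and the peracid should approach from the α face because the β face of C8 is blocked by the syn-axial C20 methyl, which places the epoxide oxygen 8α.

Step 12
Reactants: 16 (13R)-8α,17-epoxy-13-(triethylsilyloxy)labd-14-en-6α-ol
Product: 17 (13R)-13-(triethylsilyloxy)labd-14-ene-6α,8α-diol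
Conditions: LiAlH4, THF, 0 °C to rt
Reagents that add atoms: none
Why: Hydride opens the spiro epoxide by SN2 attack at the unhindered CH2 carbon (C17), which leaves the 8α tertiary alcohol and the axial 8β methyl of the sclareol series without touching the C8–O bond.

Step 13
Reactants: 17 (13R)-13-(triethylsilyloxy)labd-14-ene-6α,8α-diol
Product: 18 6α-hydroxysclareol [(13R)-labd-14-ene-6α,8α,13-triol]
Conditions: Bu4NF, THF, rt to 40 °C
Reagents that add atoms: none
Why: Fluoride cleaves the tertiary triethylsilyl ether (driven by Si–F bond formation) under non-acidic conditions, so the tertiary allylic C13 carbinol is freed without ionisation or allylic transposition.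

Step 14
Reactants: 18 6α-hydroxysclareol; 19 angelic acid [(Z)-2-methylbut-2-enoic acid]
Product: 21 6α-angeloyloxysclareol [(13R)-6α-[(Z)-2-methylbut-2-enoyloxy]labd-14-ene-8α,13-diol], via angelic 2,4,6-trichlorobenzoic anhydride 20 (not isolated)
Conditions: 19, 2,4,6-trichlorobenzoyl chloride, Et3N, toluene, rt; then 18, 4-(dimethylamino)pyridine, toluene, rt to 60 °C
Reagents that add atoms: none
Why: In this Yamaguchi esterification the mixed anhydride acylates the only secondary hydroxyl (6α, equatorial) while the two tertiary hydroxyls stay free, and the protocol is an established way to transfer the angeloyl group without Z-to-E isomerisation to the tiglate.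

Compound list
1 | (R)-linalool | C=C[C@](C)(O)CCC=C(C)C | starting material
2 | (3R)-3,7-dimethyl-3-(triethylsilyloxy)octa-1,6-diene | C=C[C@](C)(O[Si](CC)(CC)CC)CCC=C(C)C | intermediate
3 | (2E,6R)-2,6-dimethyl-6-(triethylsilyloxy)octa-2,7-dien-1-ol | C=C[C@](C)(O[Si](CC)(CC)CC)CC/C=C(\C)CO | intermediate
4 | (3R,6E)-8-chloro-3,7-dimethyl-3-(triethylsilyloxy)octa-1,6-diene | C=C[C@](C)(O[Si](CC)(CC)CC)CC/C=C(\C)CCl | intermediate
5 | β-cyclocitral | CC1=C(C=O)C(C)(C)CCC1 | starting material
6 | [(2E,6R)-2,6-dimethyl-6-(triethylsilyloxy)octa-2,7-dien-1-yl]barium chloride | C=C[C@](C)(O[Si](CC)(CC)CC)CC/C=C(\C)C[Ba]Cl | intermediate (not isolated)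
7 | (1RS,3E,7R)-3,7-dimethyl-7-(triethylsilyloxy)-1-(2,6,6-trimethylcyclohex-1-en-1-yl)nona-3,8-dien-1-ol, both carbinol epimers | CC1=C(C(O)C/C(C)=C/CC[C@@](C)(O[Si](CC)(CC)CC)C=C)C(C)(C)CCC1 | intermediate
8 | (3E,7R)-3,7-dimethyl-7-(triethylsilyloxy)-1-(2,6,6-trimethylcyclohex-1-en-1-yl)nona-3,8-dien-1-one | CC1=C(C(=O)C/C(C)=C/CC[C@@](C)(O[Si](CC)(CC)CC)C=C)C(C)(C)CCC1 | intermediate
9 | (1S,3E,7R)-3,7-dimethyl-7-(triethylsilyloxy)-1-(2,6,6-trimethylcyclohex-1-en-1-yl)nona-3,8-dien-1-ol | CC1=C([C@@H](O)C/C(C)=C/CC[C@@](C)(O[Si](CC)(CC)CC)C=C)C(C)(C)CCC1 | intermediate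
10 | potassium alkoxide of 9 | CC1=C([C@@H]([O-])C/C(C)=C/CC[C@@](C)(O[Si](CC)(CC)CC)C=C)C(C)(C)CCC1.[K+] | intermediate (not isolated)
11 | potassium enolate of aldehyde 12 (C5=C6–O, oxygen cis to C4) | C=C[C@](C)(O[Si](CC)(CC)CC)CC[C@@H](C(C)=C)[C@@]1(C)CCCC(C)(C)/C1=C\[O-].[K+] | intermediate (not isolated)
12 | (13R)-13-(triethylsilyloxy)-6,7-secolabda-7,14-dien-6-al (5α-H, 9α-H, 10β-methyl) | C=C[C@](C)(O[Si](CC)(CC)CC)CC[C@@H](C(C)=C)[C@@]1(C)CCCC(C)(C)[C@@H]1C=O | intermediate
13 | (13R)-13-(triethylsilyloxy)labda-8(17),14-dien-6β-ol | C=C[C@](C)(O[Si](CC)(CC)CC)CC[C@@H]1[C@@]2(C)CCCC(C)(C)[C@@H]2[C@H](O)CC1=C | intermediate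
14 | (13R)-13-(triethylsilyloxy)labda-8(17),14-dien-6-one | C=C[C@](C)(O[Si](CC)(CC)CC)CC[C@@H]1[C@@]2(C)CCCC(C)(C)[C@@H]2C(=O)CC1=C | intermediate
15 | (13R)-13-(triethylsilyloxy)labda-8(17),14-dien-6α-ol | C=C[C@](C)(O[Si](CC)(CC)CC)CC[C@@H]1[C@@]2(C)CCCC(C)(C)[C@@H]2[C@@H](O)CC1=C | intermediate
16 | (13R)-8α,17-epoxy-13-(triethylsilyloxy)labd-14-en-6α-ol | C=C[C@](C)(O[Si](CC)(CC)CC)CC[C@@H]1[C@@]2(C)CCCC(C)(C)[C@@H]2[C@@H](O)C[C@]13CO3 | intermediate
17 | (13R)-13-(triethylsilyloxy)labd-14-ene-6α,8α-diol | C=C[C@](C)(O[Si](CC)(CC)CC)CC[C@@H]1[C@@]2(C)CCCC(C)(C)[C@@H]2[C@@H](O)C[C@@]1(C)O | intermediate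
18 | 6α-hydroxysclareol, (13R)-labd-14-ene-6α,8α,13-triol | C=C[C@](C)(O)CC[C@@H]1[C@@]2(C)CCCC(C)(C)[C@@H]2[C@@H](O)C[C@@]1(C)O | intermediate
19 | angelic acid | C/C=C(/C)C(=O)O | starting material
20 | angelic 2,4,6-trichlorobenzoic anhydride | C/C=C(/C)C(=O)OC(=O)c1c(Cl)cc(Cl)cc1Cl | intermediate (not isolated)
21 | 6α-angeloyloxysclareol | C=C[C@](C)(O)CC[C@@H]1[C@@]2(C)CCCC(C)(C)[C@@H]2[C@@H](OC(=O)/C(C)=C\C)C[C@@]1(C)O | target

Total step count: 14. Longest linear sequence: 14 steps, from (R)-linalool 1 to 21; β-cyclocitral 5 and angelic acid 19 enter as bought compounds.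

Steps most likely to fail

Step 7. The alkoxide may fragment heterolytically at C6–C7 (retro-allylation to β-cyclocitral and an allyl anion, with recombination that loses the C6 information) faster than the congested C9–C10 bond forms, or the shift may leak through a boat. The fallback gives up charge acceleration and sets out from 9. Silylation (Me3SiCl, imidazole, CH2Cl2) gives the C6 trimethylsilyl ether F1, which cannot fragment to an allyl anion. It is rearranged thermally through the same chair (siloxy-Cope rearrangement, o-dichlorobenzene, base-washed sealed tube, 200–220 °C) to the trimethylsilyl enol ether F2. K2CO3 in MeOH at 0 °C cleaves the enol ether and equilibrates C5 to the equatorial formyl epimer, while the tertiary triethylsilyl ether stays, and the route is rejoined at aldehyde 12.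

Step 8. Bond formation may outrun hydrogen transfer (open Prins pathway), so that the C8 cation takes up chloride, loses a proton from C7 or C9 instead of C17, or starts hydride and methyl shifts. The axial approach of the aluminium-bound carbonyl between the C19 and C20 methyls may also be too slow. The fallback closes the same C6–C7 bond by an organometallic allylation and sets out from 12. Ene-type allylic chlorination of the isopropenyl group with hypochlorous acid (Ca(OCl)2, solid CO2, CH2Cl2/H2O, 0 °C; the vinyl group is too electron-poor to react) gives the 2-(chloromethyl)allyl aldehyde F3. An intramolecular Nozaki–Hiyama–Kishi-type allylation with divalent chromium (CrCl2, THF, rt) then closes ring B. Both allyl termini are CH2 groups and no cation forms at C8, so only the exocyclic 8(17) alkene can result. Whichever C6 epimer forms is oxidised in step 9, so the route is rejoined at alcohol 13.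

Step 10. Electron transfer may cleave the allylic C13–O bond of the silyl ether, or amide base may move the 8(17) alkene into conjugation with the ketone before it is reduced. The fallback changes the protecting-group order so that C13 is present as a lithium alkoxide, which cannot leave, and sets out from 14. Buffered desilylation (HF·pyridine, pyridine, THF, 0 °C) gives the 13-hydroxy ketone F4. The same thermodynamically controlled reduction (Li, NH3, THF, t-BuOH, −78 °C) gives the 6α,13-diol F5. α-Face epoxidation of the 8(17) alkene (mCPBA, NaHCO3, CH2Cl2, 0 °C) gives the epoxy diol F6, and LiAlH4 in THF opens it at C17 to rejoin the route at triol 18.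

Further compounds
F1 | step 7 | C6 trimethylsilyl ether of dienol 9 | CC1=C([C@@H](O[Si](C)(C)C)C/C(C)=C/CC[C@@](C)(O[Si](CC)(CC)CC)C=C)C(C)(C)CCC1
F2 | step 7 | trimethylsilyl enol ether of aldehyde 12 | C=C[C@](C)(O[Si](CC)(CC)CC)CC[C@@H](C(C)=C)[C@@]1(C)CCCC(C)(C)/C1=C\O[Si](C)(C)C
F3 | step 8 | (13R)-17-chloro-13-(triethylsilyloxy)-6,7-secolabda-7,14-dien-6-al | C=C[C@](C)(O[Si](CC)(CC)CC)CC[C@@H](C(=C)CCl)[C@@]1(C)CCCC(C)(C)[C@@H]1C=O
F4 | step 10 | (13R)-13-hydroxylabda-8(17),14-dien-6-one | C=C[C@](C)(O)CC[C@@H]1[C@@]2(C)CCCC(C)(C)[C@@H]2C(=O)CC1=C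
F5 | step 10 | (13R)-labda-8(17),14-diene-6α,13-diol | C=C[C@](C)(O)CC[C@@H]1[C@@]2(C)CCCC(C)(C)[C@@H]2[C@@H](O)CC1=C
F6 | step 10 | (13R)-8α,17-epoxylabd-14-ene-6α,13-diol | C=C[C@](C)(O)CC[C@@H]1[C@@]2(C)CCCC(C)(C)[C@@H]2[C@@H](O)C[C@]13CO3
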